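## Retrosynthetic overview

1. Target ⇐ acetylation ⇐ macrocyclic hydroxy lactone ⇐ intramolecular Suzuki–Miyaura coupling at C5–C6, which closes the 14-membered carbocycle last and fixes the 4E,6E-diene.
2. Seven-membered lactone ⇐ 7-exo opening of a (1R,14R)-epoxide at C14 by a (10Z)-enoic acid (inversion at C14, C1–OH set free).
3. (10Z)-Enoate ⇐ Still–Gennari olefination of an epoxy aldehyde (fragment A, C11–C5) with a boryl phosphonate (fragment B, C6–C10 plus C15).
4. Fragment A ⇐ Shi epoxidation (chiral ketone organocatalyst, sets both stereocentres) of a dienoate made by Negishi carboalumination and Johnson–Claisen rearrangement; fragment B ⇐ a new copper-catalysed borylative opening of a phosphonocyclopropane with 3-methylbut-1-yne.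
5. Ring order: oxirane, then seven-membered lactone, then fourteen-membered carbocycle.

Assumption and locants: the C10=C11 alkene, which carries no descriptor in the SMILES, is taken as the ring-enforced cis enoate of the lactone; text locants (not those of the systematic names) are C1 = CH–OAc, C2, C3, C4(Me)=C5–C6=C7(iPr), C8, C9, C10=C11, C12, C13, C14 = C(Me)–O, C15 = lactone C=O.

## Route

Step 1
Reactants: 1 pent-4-yn-1-ol
Product: 3 (4E)-5-iodo-4-methylpent-4-en-1-ol, via alkenylalane 2 (not isolated)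
Conditions: AlMe3 (3 equiv), Cp2ZrCl2 (25 mol%), CH2Cl2, 0 °C to rt; then I2, THF, −30 °C; aq. K2CO3
Reagents that add atoms: trimethylaluminium, C[Al](C)C; iodine, [I][I]
Why: Zirconium-catalysed Negishi carboalumination adds Me and Al syn across the alkyne (Me to the internal carbon) and iodinolysis of the C–Al bond goes with retention, giving the (E)-2-methylalkenyl iodide that becomes C4=C5.

Step 2
Reactants: 3 (4E)-5-iodo-4-methylpent-4-en-1-ol
Product: 4 (4E)-5-iodo-4-methylpent-4-enal
Conditions: TEMPO (2,2,6,6-tetramethylpiperidin-1-oxyl, 10 mol%), PhI(OAc)2 (1.1 equiv), CH2Cl2, rt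
Reagents that add atoms: none
Why: Oxoammonium-mediated alcohol oxidation stops at the aldehyde and leaves the alkenyl iodide untouched.

Step 3
Reactants: 4 (4E)-5-iodo-4-methylpent-4-enal; 5 isopropenylmagnesium bromide
Product: 6 (6E)-7-iodo-2,6-dimethylhepta-1,6-dien-3-ol (racemic)
Conditions: THF, −78 to −20 °C; aq. NH4Cl
Reagents that add atoms: none
Why: Grignard 1,2-addition to the aldehyde outruns iodine–magnesium exchange at low temperature, and the racemic carbinol centre is erased in step 4.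

Step 4
Reactants: 6 (6E)-7-iodo-2,6-dimethylhepta-1,6-dien-3-ol; 7 triethyl orthoacetate
Product: 9 ethyl (4E,8E)-9-iodo-4,8-dimethylnona-4,8-dienoate, via ketene acetal 8 (not isolated)
Conditions: EtCO2H (5 mol%), neat 7 (6 equiv), 140 °C, EtOH distilled off
Reagents that add atoms: none
Why: Johnson–Claisen rearrangement through a chair transition state with the carbinol substituent equatorial gives the (E)-trisubstituted C14=C1 alkene (about 97:3 expected) and the ester arm C12–C11 in one operation.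

Step 5
Reactants: 9 ethyl (4E,8E)-9-iodo-4,8-dimethylnona-4,8-dienoate
Product: 10 ethyl 3-[(2R,3R)-3-[(3E)-4-iodo-3-methylbut-3-en-1-yl]-2-methyloxiran-2-yl]propanoate
Conditions: Shi ketone (1,2:4,5-di-O-isopropylidene-β-D-erythro-2,3-hexodiulo-2,6-pyranose, 30 mol%), KHSO5 (as 2KHSO5·KHSO4·K2SO4, 1.4 equiv), K2CO3, Bu4NHSO4 (cat.), MeCN/CH2(OMe)2, aq. Na2B4O7 buffer (pH 10.5), 0 °C
Reagents that add atoms: potassium peroxymonosulfate, [K+].[O-]S(=O)(=O)OO
Why: Shi asymmetric epoxidation (chiral dioxirane, spiro transition state) delivers oxygen to one face of the electron-rich (E)-trialkyl alkene and sets C14 and C1 together as (R,R) (90–95% ee expected for this alkene class), while the iodine-deactivated alkenyl iodide should not react.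

Step 6
Reactants: 10 ethyl 3-[(2R,3R)-3-[(3E)-4-iodo-3-methylbut-3-en-1-yl]-2-methyloxiran-2-yl]propanoate
Product: 11 3-[(2R,3R)-3-[(3E)-4-iodo-3-methylbut-3-en-1-yl]-2-methyloxiran-2-yl]propanal
Conditions: iBu2AlH (1.1 equiv), toluene, −78 °C; MeOH quench
Reagents that add atoms: none
Why: Half-reduction of the ester at −78 °C through the stable tetrahedral aluminium hemiacetal gives the aldehyde without opening the epoxide.

Step 7
Reactants: 12 methyl 2-[bis(2,2,2-trifluoroethoxy)phosphoryl]acetate; 13 1,2-dibromoethane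
Product: 14 methyl 1-[bis(2,2,2-trifluoroethoxy)phosphoryl]cyclopropane-1-carboxylate
Conditions: K2CO3 (2.5 equiv), Bu4NBr (cat.), DMF, 50 °C
Reagents that add atoms: none
Why: Double alkylation of the active methylene (SN2, then fast 3-exo-tet closure) is the standard malonate-type cyclopropanation and uses a base too weak to attack the trifluoroethyl phosphonate esters.

Step 8
Reactants: 14 methyl 1-[bis(2,2,2-trifluoroethoxy)phosphoryl]cyclopropane-1-carboxylate; 15 3-methylbut-1-yne
Product: 17 methyl (5E)-2-[bis(2,2,2-trifluoroethoxy)phosphoryl]-5-(propan-2-yl)-6-(4,4,5,5-tetramethyl-1,3,2-dioxaborolan-2-yl)hex-5-enoate (fragment B), via lithium phosphonoenolate 16 (not isolated)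
Conditions: CuCl (10 mol%), Xantphos (4,5-bis(diphenylphosphino)-9,9-dimethylxanthene, 12 mol%), LiOtBu (1.2 equiv), B2pin2 (1.1 equiv), THF, 0 to 40 °C; aq. NH4Cl
Reagents that add atoms: bis(pinacolato)diboron, CC1(C)OB(OC1(C)C)B1OC(C)(C)C(C)(C)O1
Why: Proposed new method: copper-catalysed borylative homoconjugate addition, in which LCu–Bpin adds syn across the terminal alkyne (boron to the CH terminus, copper to the carbon bearing iPr) and the β-boryl alkenylcopper, having no proton source or other electrophile available, opens the doubly acceptor-activated cyclopropane at a CH2 group to form C7–C8 and a stabilised phosphonoacetate enolate that LiOtBu exchanges off copper, so boron ends cis to the new CH2CH2 chain (the later C6=C7 geometry); the closest known reactions are the copper-catalysed alkylboration of alkynes with alkyl halides and the ring-opening of cyclopropane-1,1-diesters by organocuprates.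

Step 9
Reactants: 11 3-[(2R,3R)-3-[(3E)-4-iodo-3-methylbut-3-en-1-yl]-2-methyloxiran-2-yl]propanal; 17 fragment B
Product: 18 methyl (2Z)-5-[(2R,3R)-3-[(3E)-4-iodo-3-methylbut-3-en-1-yl]-2-methyloxiran-2-yl]-2-[(3E)-3-(propan-2-yl)-4-(4,4,5,5-tetramethyl-1,3,2-dioxaborolan-2-yl)but-3-en-1-yl]pent-2-enoate
Conditions: KN(SiMe3)2 (1.15 equiv), 18-crown-6 (3 equiv), THF, −78 °C
Reagents that add atoms: none
Why: In the Still–Gennari variant of the Horner–Wadsworth–Emmons olefination the electron-poor bis(trifluoroethyl) phosphonate eliminates fast from the kinetic adduct under dissociating K+/crown conditions, giving the (Z)-enoate with the ester cis to C12 (about 10:1 expected), as lactone closure requires.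

Step 10
Reactants: 18 the (2Z)-enoate epoxide
Product: 20 (7S)-7-[(1R,4E)-1-hydroxy-5-iodo-4-methylpent-4-en-1-yl]-7-methyl-3-[(3E)-3-(propan-2-yl)-4-(4,4,5,5-tetramethyl-1,3,2-dioxaborolan-2-yl)but-3-en-1-yl]-6,7-dihydro-5H-oxepin-2-one, via epoxy acid 19 (not isolated)
Conditions: LiOH (5 equiv), THF/MeOH/H2O, rt; aq. HCl to pH 3; then camphor-10-sulfonic acid (10 mol%), CH2Cl2, 0 °C to rt
Reagents that add atoms: lithium hydroxide, [Li+].[OH-]
Why: After saponification, acid-catalysed intramolecular epoxide opening by the (Z)-held carboxylic acid takes the 7-exo path at the tertiary carbon with inversion, so C14 becomes (S) carrying the lactone oxygen while C1 keeps its (R) oxygen as the free alcohol (net anti addition across the former (E)-alkene).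

Step 11
Reactants: 20 the hydroxy lactone
Product: 21 (1S,2R,5E,7E,11Z)-2-hydroxy-1,5-dimethyl-8-(propan-2-yl)-15-oxabicyclo[9.3.2]hexadeca-5,7,11-trien-16-one
Conditions: Pd(PPh3)4 (20 mol%), TlOEt (2.5 equiv), THF/H2O 4:1, 1 mM by slow addition, rt
Reagents that add atoms: none
Why: Intramolecular Suzuki–Miyaura coupling is stereoretentive at both alkenyl partners, so the 14-membered ring closes at C5–C6 with the (4E,6E)-diene geometry fixed in steps 1 and 8.

Step 12
Reactants: 21 the macrocyclic hydroxy lactone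
Product: 22 [(1S,2R,5E,7E,11Z)-1,5-dimethyl-16-oxo-8-(propan-2-yl)-15-oxabicyclo[9.3.2]hexadeca-5,7,11-trien-2-yl] acetate (CNP0291129.1)
Conditions: Ac2O (3 equiv), 4-(dimethylamino)pyridine (0.2 equiv), Et3N, CH2Cl2, rt
Reagents that add atoms: acetic anhydride, CC(=O)OC(C)=O
Why: Nucleophile-catalysed acylation of the only hydroxyl group gives the C1 acetate without touching the stereocentres, the lactone or the diene.

## Compound list

1 | pent-4-yn-1-ol | C#CCCCO | starting material
2 | alkenylalane, [(1E)-5-(dimethylalumanyloxy)-2-methylpent-1-en-1-yl]dimethylalumane | C[Al](C)/C=C(\C)CCCO[Al](C)C | intermediate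
3 | (4E)-5-iodo-4-methylpent-4-en-1-ol | OCCC/C(C)=C/I | intermediate
4 | (4E)-5-iodo-4-methylpent-4-enal | O=CCC/C(C)=C/I | intermediate
5 | isopropenylmagnesium bromide | CC(=C)[Mg]Br | starting material
6 | (6E)-7-iodo-2,6-dimethylhepta-1,6-dien-3-ol (racemic) | CC(=C)C(O)CC/C(C)=C/I | intermediate
7 | triethyl orthoacetate | CC(OCC)(OCC)OCC | starting material
8 | ketene acetal, (1E)-5-[(1-ethoxyethenyl)oxy]-1-iodo-2,6-dimethylhepta-1,6-diene | C=C(OCC)OC(C(C)=C)CC/C(C)=C/I | intermediate
9 | ethyl (4E,8E)-9-iodo-4,8-dimethylnona-4,8-dienoate | CCOC(=O)CC/C(C)=C/CC/C(C)=C/I | intermediate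
10 | ethyl 3-[(2R,3R)-3-[(3E)-4-iodo-3-methylbut-3-en-1-yl]-2-methyloxiran-2-yl]propanoate | CCOC(=O)CC[C@@]1(C)O[C@@H]1CC/C(C)=C/I | intermediate
11 | 3-[(2R,3R)-3-[(3E)-4-iodo-3-methylbut-3-en-1-yl]-2-methyloxiran-2-yl]propanal | O=CCC[C@@]1(C)O[C@@H]1CC/C(C)=C/I | intermediate
12 | methyl 2-[bis(2,2,2-trifluoroethoxy)phosphoryl]acetate | COC(=O)CP(=O)(OCC(F)(F)F)OCC(F)(F)F | starting material
13 | 1,2-dibromoethane | BrCCBr | starting material
14 | methyl 1-[bis(2,2,2-trifluoroethoxy)phosphoryl]cyclopropane-1-carboxylate | COC(=O)C1(CC1)P(=O)(OCC(F)(F)F)OCC(F)(F)F | intermediate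
15 | 3-methylbut-1-yne | CC(C)C#C | starting material
16 | lithium phosphonoenolate of 17 | [Li+].COC(=O)[C-](CC/C(C(C)C)=C\B1OC(C)(C)C(C)(C)O1)P(=O)(OCC(F)(F)F)OCC(F)(F)F | intermediate
17 | methyl (5E)-2-[bis(2,2,2-trifluoroethoxy)phosphoryl]-5-(propan-2-yl)-6-(4,4,5,5-tetramethyl-1,3,2-dioxaborolan-2-yl)hex-5-enoate (fragment B, racemic at C2) | COC(=O)C(CC/C(C(C)C)=C\B1OC(C)(C)C(C)(C)O1)P(=O)(OCC(F)(F)F)OCC(F)(F)F | intermediate
18 | methyl (2Z)-5-[(2R,3R)-3-[(3E)-4-iodo-3-methylbut-3-en-1-yl]-2-methyloxiran-2-yl]-2-[(3E)-3-(propan-2-yl)-4-(4,4,5,5-tetramethyl-1,3,2-dioxaborolan-2-yl)but-3-en-1-yl]pent-2-enoate | COC(=O)/C(CC/C(C(C)C)=C\B1OC(C)(C)C(C)(C)O1)=C\CC[C@@]2(C)O[C@@H]2CC/C(C)=C/I | intermediate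
19 | epoxy acid, the carboxylic acid of 18 | OC(=O)/C(CC/C(C(C)C)=C\B1OC(C)(C)C(C)(C)O1)=C\CC[C@@]2(C)O[C@@H]2CC/C(C)=C/I | intermediate
20 | (7S)-7-[(1R,4E)-1-hydroxy-5-iodo-4-methylpent-4-en-1-yl]-7-methyl-3-[(3E)-3-(propan-2-yl)-4-(4,4,5,5-tetramethyl-1,3,2-dioxaborolan-2-yl)but-3-en-1-yl]-6,7-dihydro-5H-oxepin-2-one | O[C@H](CC/C(C)=C/I)[C@]1(C)CCC=C(CC/C(C(C)C)=C\B2OC(C)(C)C(C)(C)O2)C(=O)O1 | intermediate
21 | (1S,2R,5E,7E,11Z)-2-hydroxy-1,5-dimethyl-8-(propan-2-yl)-15-oxabicyclo[9.3.2]hexadeca-5,7,11-trien-16-one | O[C@@H]1CC/C(C)=C/C=C(/C(C)C)CCC2=CCC[C@]1(C)OC2=O | intermediate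
22 | [(1S,2R,5E,7E,11Z)-1,5-dimethyl-16-oxo-8-(propan-2-yl)-15-oxabicyclo[9.3.2]hexadeca-5,7,11-trien-2-yl] acetate (CNP0291129.1) | CC(=O)O[C@@H]1CC/C(C)=C/C=C(/C(C)C)CCC2=CCC[C@]1(C)OC2=O | target

## Step count and risks

Total: 12 steps. Longest linear sequence: 10 steps (steps 1–6 and 9–12); fragment B takes two steps (7 and 8).

**Step 8 (the proposed new reaction).** The hindered alkenylcopper may be too weak a nucleophile for the cyclopropane, or may be quenched by the acidic alkyne C–H. The fallback uses known chemistry only; it sets out from 15 (with 12) and comes back at 17. Known copper-catalysed alkylboration of 15 with B2pin2 and tert-butyl(2-iodoethoxy)dimethylsilane (CuCl, Xantphos, NaOtBu, THF) gives the alkenylboronate silyl ether F1 with the same syn geometry. Acid methanolysis (camphor-10-sulfonic acid, MeOH, 0 °C) gives the alkenylboronate alcohol F2. Iodination (I2, PPh3, imidazole) gives the alkenylboronate iodide F3. Alkylation of the sodium salt of 12 with F3 (NaH, DMF) then gives 17.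

**Step 10 (7-exo lactonisation).** The carboxylic acid is a weak nucleophile, so epoxide rearrangement to a ketone or cation–alkene cyclisation could compete, and the boronate may suffer during saponification. The fallback sets out from 18 and comes back at 21 by closing the carbocycle first. Suzuki–Miyaura macrocyclisation of 18 (Pd(PPh3)4, TlOEt, high dilution) gives the macrocyclic epoxy ester F4. Hydrolysis with Me3SnOH (1,2-dichloroethane, 70 °C) followed by catalytic camphor-10-sulfonic acid then lets the ring hold the acid over C14 for a transannular epoxide opening that gives 21 directly.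

**Step 11 (Suzuki macrocyclisation).** Oligomerisation or protodeboronation of the hindered partners could win over ring closure. The fallback moves the ring closure from C5–C6 to C10=C11; it sets out from 10 (with 17) and comes back at 21. Intermolecular Suzuki–Miyaura coupling of 10 with 17 (Pd(PPh3)4, K3PO4, DMF) gives the open-chain diene phosphonate F5. NaH masks the phosphonoacetate as its sodium enolate, and iBu2AlH at −78 °C then reduces only the ethyl ester to give the open-chain aldehyde phosphonate F6. Intramolecular Still–Gennari olefination (KN(SiMe3)2, 18-crown-6, THF, 1 mM, −78 °C) gives the macrocyclic epoxy ester F4, which is hydrolysed and lactonised to 21 as in the step 10 fallback.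

## Further compounds

F1 | step 8 | alkenylboronate silyl ether, tert-butyldimethyl{[(3E)-3-(propan-2-yl)-4-(4,4,5,5-tetramethyl-1,3,2-dioxaborolan-2-yl)but-3-en-1-yl]oxy}silane | CC(C)/C(CCO[Si](C)(C)C(C)(C)C)=C/B1OC(C)(C)C(C)(C)O1
F2 | step 8 | alkenylboronate alcohol, (3E)-3-(propan-2-yl)-4-(4,4,5,5-tetramethyl-1,3,2-dioxaborolan-2-yl)but-3-en-1-ol | CC(C)/C(CCO)=C/B1OC(C)(C)C(C)(C)O1
F3 | step 8 | alkenylboronate iodide, 2-[(1E)-4-iodo-2-(propan-2-yl)but-1-en-1-yl]-4,4,5,5-tetramethyl-1,3,2-dioxaborolane | CC(C)/C(CCI)=C/B1OC(C)(C)C(C)(C)O1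
F4 | step 10 | macrocyclic epoxy ester, methyl (1R,14R,4E,6E,10Z)-1,14-epoxy-4,14-dimethyl-7-(propan-2-yl)cyclotetradeca-4,6,10-triene-10-carboxylate (text locants) | COC(=O)/C1=C\CC[C@@]2(C)O[C@@H]2CC/C(C)=C/C=C(/C(C)C)CC1
F5 | step 11 | open-chain diene phosphonate, ethyl 3-[(2R,3R)-3-[(3E,5E)-9-[bis(2,2,2-trifluoroethoxy)phosphoryl]-10-methoxy-3-methyl-10-oxo-6-(propan-2-yl)deca-3,5-dien-1-yl]-2-methyloxiran-2-yl]propanoate | CCOC(=O)CC[C@@]1(C)O[C@@H]1CC/C(C)=C/C=C(/C(C)C)CCC(C(=O)OC)P(=O)(OCC(F)(F)F)OCC(F)(F)F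
F6 | step 11 | open-chain aldehyde phosphonate, methyl (5E,7E)-2-[bis(2,2,2-trifluoroethoxy)phosphoryl]-8-methyl-10-[(2R,3R)-3-methyl-3-(3-oxopropyl)oxiran-2-yl]-5-(propan-2-yl)deca-5,7-dienoate | O=CCC[C@@]1(C)O[C@@H]1CC/C(C)=C/C=C(/C(C)C)CCC(C(=O)OC)P(=O)(OCC(F)(F)F)OCC(F)(F)F
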